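**Retrosynthetic overview**

1. Numbering: lactone O1, C2 (C=O), C3 (methyl), C4 (enol), C5; chain C6–C18 from C5 to the furan. The plan rests on C4–C8: five carbons with carboxyl-level carbons at both ends (C4, C8), oxygen on C5 and a methyl on C7, which is D-glutamic acid (N exchanged for O with retention) methylated at its γ-carbon.
2. Ring A (the tetronic acid, O1–C5) is closed last by Dieckmann condensation of a C5 O-propionate onto a C4 methyl ester (C3–C4 bond). The furan is bought intact as 3-bromofuran. A γ-butyrolactone made from D-glutamic acid serves only as a stereochemical relay and is opened again.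
3. Key disconnection C8=C9: Julia–Kocienski olefination of the C8 aldehyde (C4–C8 carrying the O5 propionate) with the allylic C9 1-phenyltetrazol-5-yl sulfone (C9–C18 with the furan).
4. Aldehyde: D-glutamic acid → (R)-silyloxymethyl butyrolactone → α-methylation and kinetic enolate protonation (cis, sets C7) → Weinreb amide opening, O5 propionylation, Cp2Zr(H)Cl reduction.
5. Sulfone: (S)-citronellol supplies C13–C18 with C15. C1 is propargylated (C10–C12), the cleaved alkene end is joined to 3-bromofuran by Negishi coupling, and carboalumination/hydroxymethylation sets (E)-C10=C11 and adds C9 before thioether formation and oxidation.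

Key step: step 18

Remark: the 3-methyl lactone of step 4 is carried on as its C3-epimer mixture, because step 5 passes through the enolate in which C3 is planar.
Remark: at the methyl-bearing carbon of the citronellol-derived chain the R/S label changes between compounds only because CIP priorities change; no step touches that centre.

**Route**

Step 1
Reactants: 1 D-glutamic acid
Product: 2 (2R)-5-oxooxolane-2-carboxylic acid
Conditions: NaNO2, aq. HCl, 0 °C → rt
Reagents that add atoms: none
Why: Diazotisation of the α-amino acid with neighbouring-carboxylate participation (double inversion) lets the side-chain carboxylate oxygen replace nitrogen with net retention, so the future C5 is taken from the chiral pool as R.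

Step 2
Reactants: 2 (2R)-5-oxooxolane-2-carboxylic acid
Product: 3 (5R)-5-(hydroxymethyl)oxolan-2-one
Conditions: BH3·SMe2, THF, 0 °C → rt; MeOH
Reagents that add atoms: none
Why: Borane reduces a carboxylic acid much faster than a lactone (chemoselective borane reduction), and the stereocentre is not involved.

Step 3
Reactants: 3 (5R)-5-(hydroxymethyl)oxolan-2-one
Product: 4 (5R)-5-{[(tert-butyldiphenylsilyl)oxy]methyl}oxolan-2-one
Conditions: tBuPh2SiCl, imidazole, DMF, rt
Reagents that add atoms: tert-butyl(chloro)diphenylsilane CC(C)(C)[Si](Cl)(c1ccccc1)c1ccccc1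
Why: Imidazole-promoted silylation of a primary alcohol gives a bulky ether that survives enolate, aluminium amide and olefination conditions and later shields one lactone face.

Step 4
Reactants: 4 (5R)-5-{[(tert-butyldiphenylsilyl)oxy]methyl}oxolan-2-one
Product: 6 (5R)-5-{[(tert-butyldiphenylsilyl)oxy]methyl}-3-methyloxolan-2-one as the C3-epimer mixture, via lithium lactone enolate 5 (not isolated)
Conditions: LiN(iPr)2, THF, −78 °C; MeI, −78 °C
Reagents that add atoms: iodomethane CI
Why: Lactone enolate alkylation introduces the C7 methyl group, mainly anti to the C5 substituent (trans), but the C3 configuration formed here is irrelevant because step 5 re-enolises.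

Step 5
Reactants: 6 (5R)-5-{[(tert-butyldiphenylsilyl)oxy]methyl}-3-methyloxolan-2-one (C3-epimer mixture)
Product: 8 (3R,5R)-5-{[(tert-butyldiphenylsilyl)oxy]methyl}-3-methyloxolan-2-one (cis), via lithium methyl-lactone enolate 7 (not isolated)
Conditions: LiN(iPr)2, THF, −78 °C; then 2,6-di-tert-butyl-4-methylphenol, THF, −78 °C; H2O
Reagents that add atoms: none
Why: Kinetic protonation of the planar enolate by a bulky phenol should occur on the face opposite the silyloxymethyl group, which places the methyl cis to it and sets the future C7 as R by substrate control (diastereoselective enolate protonation).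

Step 6
Reactants: 8 (3R,5R)-5-{[(tert-butyldiphenylsilyl)oxy]methyl}-3-methyloxolan-2-one
Product: 9 (2R,4R)-5-[(tert-butyldiphenylsilyl)oxy]-4-hydroxy-N-methoxy-N,2-dimethylpentanamide
Conditions: MeNH(OMe)·HCl, Me3Al, CH2Cl2, 0 °C → rt; aq. KNaC4H4O6 (Rochelle salt)
Reagents that add atoms: N,O-dimethylhydroxylamine hydrochloride CNOC.Cl
Why: Weinreb aminolysis of a lactone with the aluminium amide opens the ring at the acyl carbon under non-basic conditions, so neither stereocentre is touched.

Step 7
Reactants: 9 (2R,4R)-5-[(tert-butyldiphenylsilyl)oxy]-4-hydroxy-N-methoxy-N,2-dimethylpentanamide; 10 propanoyl chloride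
Product: 11 (2R,4R)-1-[(tert-butyldiphenylsilyl)oxy]-5-[methoxy(methyl)amino]-4-methyl-5-oxopentan-2-yl propanoate
Conditions: pyridine, DMAP (cat.), CH2Cl2, 0 °C
Reagents that add atoms: none
Why: DMAP-catalysed O-acylation of the secondary alcohol, done at once to prevent relactonisation, installs the acyl group that later becomes C2 and C3 of the lactone.

Step 8
Reactants: 11 (2R,4R)-1-[(tert-butyldiphenylsilyl)oxy]-5-[methoxy(methyl)amino]-4-methyl-5-oxopentan-2-yl propanoate
Product: 12 (2R,4R)-5-[(tert-butyldiphenylsilyl)oxy]-2-methyl-4-(propanoyloxy)pentanal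
Conditions: Cp2Zr(H)Cl (Schwartz reagent), THF, rt, short time; used crude
Reagents that add atoms: none
Why: Hydrozirconation of the amide carbonyl gives a zirconated hemiaminal that releases the aldehyde only on work-up (amide-to-aldehyde reduction with Cp2Zr(H)Cl), which leaves the propionate and silyl ether untouched and exposes the α-methyl aldehyde to no base.

Step 9
Reactants: 13 (S)-citronellol
Product: 14 (6S)-8-iodo-2,6-dimethyloct-2-ene
Conditions: I2, PPh3, imidazole, CH2Cl2, 0 °C → rt
Reagents that add atoms: iodine II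
Why: Appel-type iodination converts the primary alcohol to the iodide by SN2 displacement of the alkoxyphosphonium, away from the stereocentre.

Step 10
Reactants: 14 (6S)-8-iodo-2,6-dimethyloct-2-ene; 15 trimethyl(prop-1-yn-1-yl)silane
Product: 17 [(6R)-6,10-dimethylundec-9-en-1-yn-1-yl]trimethylsilane, via (3-lithioprop-1-yn-1-yl)trimethylsilane 16 (not isolated)
Conditions: 15, nBuLi, THF, −78 → −20 °C; then 14, −78 °C → rt
Reagents that add atoms: none
Why: SN2 alkylation of the propargylic lithium reagent by the primary iodide adds C10–C12 as a silyl-protected alkyne (propargylation with lithiated 1-silylpropyne).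

Step 11
Reactants: 17 [(6R)-6,10-dimethylundec-9-en-1-yn-1-yl]trimethylsilane
Product: 19 (4R)-4-methyl-9-(trimethylsilyl)non-8-yn-1-ol, via silylalkynyl aldehyde 18 (not isolated)
Conditions: O3, CH2Cl2/MeOH, −78 °C (Sudan Red 7B end point); then NaBH4, −78 °C → rt
Reagents that add atoms: ozone [O-][O+]=O
Why: Ozonolysis with reductive work-up cleaves only the electron-rich trisubstituted alkene, which reacts far faster than the silylalkyne when ozone is titrated to the indicator end point, and exposes C18 as a primary alcohol.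

Step 12
Reactants: 19 (4R)-4-methyl-9-(trimethylsilyl)non-8-yn-1-ol
Product: 20 [(6R)-9-iodo-6-methylnon-1-yn-1-yl]trimethylsilane
Conditions: I2, PPh3, imidazole, CH2Cl2, 0 °C → rt
Reagents that add atoms: iodine II
Why: Appel-type iodination of the primary alcohol provides the handle for zinc insertion.

Step 13
Reactants: 20 [(6R)-9-iodo-6-methylnon-1-yn-1-yl]trimethylsilane; 21 3-bromofuran
Product: 23 [(6S)-9-(furan-3-yl)-6-methylnon-1-yn-1-yl]trimethylsilane, via alkylzinc iodide 22 (not isolated)
Conditions: Zn dust (BrCH2CH2Br, Me3SiCl activation), LiCl, THF, 40 °C; then 21, Pd(OAc)2 (cat.), SPhos (cat.), THF, rt → 50 °C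
Reagents that add atoms: none
Why: Zinc insertion into the primary iodide followed by Negishi cross-coupling (oxidative addition of zerovalent palladium into the furyl C–Br bond, transmetallation, reductive elimination) forms the C18–furan bond, and alkylzinc halides tolerate the silylalkyne.

Step 14
Reactants: 23 [(6S)-9-(furan-3-yl)-6-methylnon-1-yn-1-yl]trimethylsilane
Product: 24 3-[(4R)-4-methylnon-8-yn-1-yl]furan
Conditions: K2CO3, MeOH, rt
Reagents that add atoms: none
Why: Base-catalysed methanolysis of the alkynyl C–Si bond (protiodesilylation) frees the terminal alkyne.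

Step 15
Reactants: 24 3-[(4R)-4-methylnon-8-yn-1-yl]furan
Product: 26 (2E,7R)-10-(furan-3-yl)-3,7-dimethyldec-2-en-1-ol, via (E)-alkenyldimethylalane 25 (not isolated)
Conditions: Me3Al, Cp2ZrCl2 (cat.), CH2Cl2, 0 °C → rt; then (CH2O)n, THF, 0 °C → rt; aq. KNaC4H4O6
Reagents that add atoms: trimethylaluminium C[Al](C)C; paraformaldehyde (as formaldehyde) C=O
Why: Negishi zirconium-catalysed carboalumination adds methyl and aluminium syn across the terminal alkyne with methyl on the internal carbon, and hydroxymethylation of the alkenylalane with retention fixes (E)-C10=C11 and adds C9.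

Step 16
Reactants: 26 (2E,7R)-10-(furan-3-yl)-3,7-dimethyldec-2-en-1-ol
Product: 27 5-{[(2E,7R)-10-(furan-3-yl)-3,7-dimethyldec-2-en-1-yl]sulfanyl}-1-phenyl-1H-tetrazole
Conditions: 1-phenyl-1H-tetrazole-5-thiol, PPh3, DIAD, THF, 0 °C → rt
Reagents that add atoms: 1-phenyl-1H-tetrazole-5-thiol Sc1nnnn1-c1ccccc1
Why: Mitsunobu thioetherification of the primary allylic alcohol with the acidic heteroaryl thiol proceeds by direct SN2 displacement without allylic transposition.

Step 17
Reactants: 27 5-{[(2E,7R)-10-(furan-3-yl)-3,7-dimethyldec-2-en-1-yl]sulfanyl}-1-phenyl-1H-tetrazole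
Product: 28 5-{[(2E,7R)-10-(furan-3-yl)-3,7-dimethyldec-2-en-1-yl]sulfonyl}-1-phenyl-1H-tetrazole
Conditions: (NH4)6Mo7O24·4H2O (cat.), 30% aq. H2O2, EtOH, 0 °C → rt
Reagents that add atoms: hydrogen peroxide OO
Why: (NH4)6Mo7O24-catalysed H2O2 oxidation of sulfide to sulfone is the standard entry to allylic tetrazolyl sulfones and normally spares trisubstituted alkenes, and it is kept cold and short for the sake of the furan.

Step 18
Reactants: 28 5-{[(2E,7R)-10-(furan-3-yl)-3,7-dimethyldec-2-en-1-yl]sulfonyl}-1-phenyl-1H-tetrazole; 12 (2R,4R)-5-[(tert-butyldiphenylsilyl)oxy]-2-methyl-4-(propanoyloxy)pentanal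
Product: 32 (2R,4R,5E,7E,12R)-1-[(tert-butyldiphenylsilyl)oxy]-15-(furan-3-yl)-4,8,12-trimethylpentadeca-5,7-dien-2-yl propanoate, via potassium sulfonyl carbanion 29 (not isolated), via potassium β-alkoxy sulfone 30 (not isolated), via potassium sulfinate 31 (not isolated)
Conditions: 28, KN(SiMe3)2, DME, −78 °C, 30 min; then 12 in DME, −78 °C → rt; aq. NH4Cl
Reagents that add atoms: none
Why: This is a Julia–Kocienski olefination, whose closest known form is the coupling of an α-branched aldehyde with an allylic 1-phenyltetrazolyl sulfone: carbanion 29 adds to the aldehyde carbonyl to give alkoxide 30, the alkoxide attacks the tetrazole ipso carbon (Smiles rearrangement) to give sulfinate 31, and antiperiplanar loss of SO2 and the tetrazolone anion leaves the C8=C9 alkene. No ring closes and no stereocentre is created; the step makes the one skeletal bond C8–C9 that joins the two halves. The selectivity needed is E geometry at C8=C9, which the α-methyl branch of the aldehyde and the potassium counter-ion in a polar ether should secure through an open transition state leading to the anti adduct and a stereospecific anti elimination. C10=C11 should keep its E geometry because the allylic anion is made and consumed at −78 °C. C7 should survive because the sulfone is metallated completely before the aldehyde is added, so no free amide base meets the enolisable aldehyde, and at −78 °C the carbanion adds to the aldehyde far faster than to the propionate.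

Step 19
Reactants: 32 (2R,4R,5E,7E,12R)-1-[(tert-butyldiphenylsilyl)oxy]-15-(furan-3-yl)-4,8,12-trimethylpentadeca-5,7-dien-2-yl propanoate
Product: 33 (2R,4R,5E,7E,12R)-15-(furan-3-yl)-1-hydroxy-4,8,12-trimethylpentadeca-5,7-dien-2-yl propanoate
Conditions: HF·pyridine, pyridine, THF, 0 °C → rt
Reagents that add atoms: none
Why: Buffered, weakly acidic fluoride desilylation removes the silyl ether without the 1,2-acyl migration of the propionate that basic fluoride sources would promote.

Step 20
Reactants: 33 (2R,4R,5E,7E,12R)-15-(furan-3-yl)-1-hydroxy-4,8,12-trimethylpentadeca-5,7-dien-2-yl propanoate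
Product: 35 (2R,4R,5E,7E,12R)-15-(furan-3-yl)-4,8,12-trimethyl-2-(propanoyloxy)pentadeca-5,7-dienoic acid, via α-propanoyloxy aldehyde 34 (not isolated)
Conditions: TEMPO (cat.), PhI(OAc)2, MeCN/H2O, rt
Reagents that add atoms: water O
Why: Oxoammonium oxidation (TEMPO/PhI(OAc)2) in aqueous acetonitrile takes the primary alcohol through the aldehyde and its hydrate to the acid under near-neutral conditions that should spare the diene and furan and not epimerise C5.

Step 21
Reactants: 35 (2R,4R,5E,7E,12R)-15-(furan-3-yl)-4,8,12-trimethyl-2-(propanoyloxy)pentadeca-5,7-dienoic acid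
Product: 36 methyl (2R,4R,5E,7E,12R)-15-(furan-3-yl)-4,8,12-trimethyl-2-(propanoyloxy)pentadeca-5,7-dienoate
Conditions: Me3SiCHN2, toluene/MeOH, 0 °C
Reagents that add atoms: (trimethylsilyl)diazomethane C[Si](C)(C)C=[N+]=[N-]
Why: Esterification with (trimethylsilyl)diazomethane methylates the carboxylate under neutral conditions, so the α-acyloxy stereocentre and the propionate are untouched.

Step 22
Reactants: 36 methyl (2R,4R,5E,7E,12R)-15-(furan-3-yl)-4,8,12-trimethyl-2-(propanoyloxy)pentadeca-5,7-dienoate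
Product: 39 (5R)-5-[(2R,3E,5E,10R)-13-(furan-3-yl)-2,6,10-trimethyltrideca-3,5-dien-1-yl]-4-hydroxy-3-methylfuran-2(5H)-one (CNP0246504.1), via lithium propanoate enolate 37 (not isolated), via lithium tetronate 38 (not isolated)
Conditions: LiN(SiMe3)2, THF, −78 → 0 °C; cold 0.5 M HCl
Reagents that add atoms: none
Why: In this Dieckmann (intramolecular Claisen) condensation the propionate enolate attacks the methyl ester in a 5-exo-trig closure, methoxide leaves and the product is held as the stable tetronate until acidification, while C5 takes no part in bond formation and should keep its R configuration at low temperature.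

**Compound list**

1 | D-glutamic acid | N[C@H](CCC(=O)O)C(=O)O | starting material
2 | (2R)-5-oxooxolane-2-carboxylic acid | O=C1CC[C@H](C(=O)O)O1 | intermediate
3 | (5R)-5-(hydroxymethyl)oxolan-2-one | O=C1CC[C@H](CO)O1 | intermediate
4 | (5R)-5-{[(tert-butyldiphenylsilyl)oxy]methyl}oxolan-2-one | O=C1CC[C@H](CO[Si](c2ccccc2)(c2ccccc2)C(C)(C)C)O1 | intermediate
5 | lithium enolate of 4 (not isolated) | [Li+].[O-]C1=CC[C@H](CO[Si](c2ccccc2)(c2ccccc2)C(C)(C)C)O1 | intermediate
6 | (5R)-5-{[(tert-butyldiphenylsilyl)oxy]methyl}-3-methyloxolan-2-one, C3-epimer mixture (trans (3S,5R) expected to predominate) | CC1C[C@H](CO[Si](c2ccccc2)(c2ccccc2)C(C)(C)C)OC1=O | intermediate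
7 | lithium enolate of 6 (not isolated) | [Li+].[O-]C1=C(C)C[C@H](CO[Si](c2ccccc2)(c2ccccc2)C(C)(C)C)O1 | intermediate
8 | (3R,5R)-5-{[(tert-butyldiphenylsilyl)oxy]methyl}-3-methyloxolan-2-one (cis) | C[C@@H]1C[C@H](CO[Si](c2ccccc2)(c2ccccc2)C(C)(C)C)OC1=O | intermediate
9 | (2R,4R)-5-[(tert-butyldiphenylsilyl)oxy]-4-hydroxy-N-methoxy-N,2-dimethylpentanamide | CC(C)(C)[Si](c1ccccc1)(c1ccccc1)OC[C@@H](C[C@@H](C)C(=O)N(C)OC)O | intermediate
10 | propanoyl chloride | CCC(=O)Cl | starting material
11 | (2R,4R)-1-[(tert-butyldiphenylsilyl)oxy]-5-[methoxy(methyl)amino]-4-methyl-5-oxopentan-2-yl propanoate | CC(C)(C)[Si](c1ccccc1)(c1ccccc1)OC[C@@H](C[C@@H](C)C(=O)N(C)OC)OC(=O)CC | intermediate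
12 | (2R,4R)-5-[(tert-butyldiphenylsilyl)oxy]-2-methyl-4-(propanoyloxy)pentanal | CC(C)(C)[Si](c1ccccc1)(c1ccccc1)OC[C@@H](C[C@@H](C)C=O)OC(=O)CC | intermediate
13 | (S)-citronellol | OCC[C@@H](C)CCC=C(C)C | starting material
14 | (6S)-8-iodo-2,6-dimethyloct-2-ene | ICC[C@@H](C)CCC=C(C)C | intermediate
15 | trimethyl(prop-1-yn-1-yl)silane | CC#C[Si](C)(C)C | starting material
16 | (3-lithioprop-1-yn-1-yl)trimethylsilane (not isolated) | [Li]CC#C[Si](C)(C)C | intermediate
17 | [(6R)-6,10-dimethylundec-9-en-1-yn-1-yl]trimethylsilane | C[Si](C)(C)C#CCCC[C@@H](C)CCC=C(C)C | intermediate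
18 | (4R)-4-methyl-9-(trimethylsilyl)non-8-ynal (not isolated) | C[Si](C)(C)C#CCCC[C@@H](C)CCC=O | intermediate
19 | (4R)-4-methyl-9-(trimethylsilyl)non-8-yn-1-ol | C[Si](C)(C)C#CCCC[C@@H](C)CCCO | intermediate
20 | [(6R)-9-iodo-6-methylnon-1-yn-1-yl]trimethylsilane | C[Si](C)(C)C#CCCC[C@@H](C)CCCI | intermediate
21 | 3-bromofuran | Brc1ccoc1 | starting material
22 | iodo[(4R)-4-methyl-9-(trimethylsilyl)non-8-yn-1-yl]zinc (not isolated) | C[Si](C)(C)C#CCCC[C@@H](C)CCC[Zn]I | intermediate
23 | [(6S)-9-(furan-3-yl)-6-methylnon-1-yn-1-yl]trimethylsilane | C[Si](C)(C)C#CCCC[C@@H](C)CCCc1ccoc1 | intermediate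
24 | 3-[(4R)-4-methylnon-8-yn-1-yl]furan | C#CCCC[C@@H](C)CCCc1ccoc1 | intermediate
25 | [(1E,6S)-9-(furan-3-yl)-2,6-dimethylnon-1-en-1-yl]dimethylalumane (not isolated) | C[Al](C)/C=C(\C)CCC[C@@H](C)CCCc1ccoc1 | intermediate
26 | (2E,7R)-10-(furan-3-yl)-3,7-dimethyldec-2-en-1-ol | OC/C=C(\C)CCC[C@@H](C)CCCc1ccoc1 | intermediate
27 | 5-{[(2E,7R)-10-(furan-3-yl)-3,7-dimethyldec-2-en-1-yl]sulfanyl}-1-phenyl-1H-tetrazole | c1ccccc1-n1nnnc1SC/C=C(\C)CCC[C@@H](C)CCCc1ccoc1 | intermediate
28 | 5-{[(2E,7R)-10-(furan-3-yl)-3,7-dimethyldec-2-en-1-yl]sulfonyl}-1-phenyl-1H-tetrazole | c1ccccc1-n1nnnc1S(=O)(=O)C/C=C(\C)CCC[C@@H](C)CCCc1ccoc1 | intermediate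
29 | potassium salt of the C9 carbanion of 28 (not isolated) | [K+].c1ccccc1-n1nnnc1S(=O)(=O)[CH-]/C=C(\C)CCC[C@@H](C)CCCc1ccoc1 | intermediate
30 | potassium (2R,4R,7E,12R)-1-[(tert-butyldiphenylsilyl)oxy]-15-(furan-3-yl)-4,8,12-trimethyl-6-[(1-phenyl-1H-tetrazol-5-yl)sulfonyl]-2-(propanoyloxy)pentadec-7-en-5-olate (anti at the two new centres, both anti diastereomers; not isolated) | [K+].CC(C)(C)[Si](c1ccccc1)(c1ccccc1)OC[C@@H](C[C@@H](C)C([O-])C(/C=C(\C)CCC[C@@H](C)CCCc1ccoc1)S(=O)(=O)c1nnnn1-c1ccccc1)OC(=O)CC | intermediate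
31 | potassium (2R,4R,7E,12R)-1-[(tert-butyldiphenylsilyl)oxy]-15-(furan-3-yl)-4,8,12-trimethyl-5-[(1-phenyl-1H-tetrazol-5-yl)oxy]-2-(propanoyloxy)pentadec-7-ene-6-sulfinate (not isolated) | [K+].CC(C)(C)[Si](c1ccccc1)(c1ccccc1)OC[C@@H](C[C@@H](C)C(Oc1nnnn1-c1ccccc1)C(/C=C(\C)CCC[C@@H](C)CCCc1ccoc1)S(=O)[O-])OC(=O)CC | intermediate
32 | (2R,4R,5E,7E,12R)-1-[(tert-butyldiphenylsilyl)oxy]-15-(furan-3-yl)-4,8,12-trimethylpentadeca-5,7-dien-2-yl propanoate | CC(C)(C)[Si](c1ccccc1)(c1ccccc1)OC[C@@H](C[C@@H](C)/C=C/C=C(\C)CCC[C@@H](C)CCCc1ccoc1)OC(=O)CC | intermediate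
33 | (2R,4R,5E,7E,12R)-15-(furan-3-yl)-1-hydroxy-4,8,12-trimethylpentadeca-5,7-dien-2-yl propanoate | OC[C@@H](C[C@@H](C)/C=C/C=C(\C)CCC[C@@H](C)CCCc1ccoc1)OC(=O)CC | intermediate
34 | (2R,4R,5E,7E,12R)-15-(furan-3-yl)-4,8,12-trimethyl-1-oxopentadeca-5,7-dien-2-yl propanoate (not isolated) | O=C[C@@H](C[C@@H](C)/C=C/C=C(\C)CCC[C@@H](C)CCCc1ccoc1)OC(=O)CC | intermediate
35 | (2R,4R,5E,7E,12R)-15-(furan-3-yl)-4,8,12-trimethyl-2-(propanoyloxy)pentadeca-5,7-dienoic acid | OC(=O)[C@@H](C[C@@H](C)/C=C/C=C(\C)CCC[C@@H](C)CCCc1ccoc1)OC(=O)CC | intermediate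
36 | methyl (2R,4R,5E,7E,12R)-15-(furan-3-yl)-4,8,12-trimethyl-2-(propanoyloxy)pentadeca-5,7-dienoate | COC(=O)[C@@H](C[C@@H](C)/C=C/C=C(\C)CCC[C@@H](C)CCCc1ccoc1)OC(=O)CC | intermediate
37 | lithium enolate of the propanoate of 36 (not isolated) | [Li+].COC(=O)[C@@H](C[C@@H](C)/C=C/C=C(\C)CCC[C@@H](C)CCCc1ccoc1)OC([O-])=CC | intermediate
38 | lithium (5R)-5-[(2R,3E,5E,10R)-13-(furan-3-yl)-2,6,10-trimethyltrideca-3,5-dien-1-yl]-3-methyl-2-oxo-2,5-dihydrofuran-4-olate (not isolated) | [Li+].CC1=C([O-])[C@@H](C[C@@H](C)/C=C/C=C(\C)CCC[C@@H](C)CCCc2ccoc2)OC1=O | intermediate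
39 | (5R)-5-[(2R,3E,5E,10R)-13-(furan-3-yl)-2,6,10-trimethyltrideca-3,5-dien-1-yl]-4-hydroxy-3-methylfuran-2(5H)-one (CNP0246504.1) | CC1=C(O)[C@@H](C[C@@H](C)/C=C/C=C(\C)CCC[C@@H](C)CCCc2ccoc2)OC1=O | target

**Step count**

Total: 22 steps. Longest linear sequence: 14 steps (steps 9–22, from (S)-citronellol); the glutamic acid branch is 8 steps to aldehyde 12.

**Steps most likely to fail, with fallbacks**

Step 18. The allylic sulfonyl carbanion may add with poor anti selectivity or reversibly, which would give an E/Z mixture at C8=C9, and any free base may enolise the α-methyl aldehyde and erode C7. The fallback builds the diene by cross-coupling at C9–C10 instead. It sets out from aldehyde 12: Takai iodo-olefination (CrCl2, CHI3, THF, 0 °C) should give the (E)-vinyl iodide (2R,4R,5E)-1-[(tert-butyldiphenylsilyl)oxy]-6-iodo-4-methylhex-5-en-2-yl propanoate F1. Alkenylalane 25, made from alkyne 24 as in the first half of step 15, is then coupled with F1 (Pd(PPh3)4, ZnCl2, THF, rt; Negishi alkenyl–alkenyl coupling with retention of both geometries). This comes back to the route at diene 32, and the hydroxymethylation and steps 16 and 17 are then not needed.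

Step 17. The metal-peroxo oxidant may attack the furan ring or epoxidise C10=C11 before the slow second oxidation of the electron-poor sulfoxide is complete. The fallback brings sulfur in already at the sulfone level and uses the classical Julia–Lythgoe sequence. It sets out from allylic alcohol 26: CBr4/PPh3 (CH2Cl2, −20 °C) should give 3-[(4R,8E)-10-bromo-4,8-dimethyldec-8-en-1-yl]furan F2, and PhSO2Na in DMF should give 3-[(4R,8E)-10-(benzenesulfonyl)-4,8-dimethyldec-8-en-1-yl]furan F3. Lithiation (nBuLi, THF, −78 °C), addition to aldehyde 12 and trapping with Ac2O should give the β-acetoxy sulfone (2R,4R,7E,12R)-5-acetoxy-6-(benzenesulfonyl)-1-[(tert-butyldiphenylsilyl)oxy]-15-(furan-3-yl)-4,8,12-trimethylpentadec-7-en-2-yl propanoate F4 as a diastereomer mixture. Reductive elimination with sodium amalgam (Na2HPO4, THF/MeOH, −20 °C) comes back to the route at diene 32.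

Step 22. Deprotonation at C5 (α to the methyl ester and bearing the acyloxy group) may compete with enolisation of the propionate and epimerise C5, and intermolecular acyl transfer may compete with ring closure. The fallback makes the C3–C4 bond with an external enolate and frees the C5 oxygen only afterwards. It sets out from acid 35: LiOH (THF/H2O) should remove the propionate to give (2R,4R,5E,7E,12R)-15-(furan-3-yl)-2-hydroxy-4,8,12-trimethylpentadeca-5,7-dienoic acid F5. 2-Methoxypropene with pyridinium p-toluenesulfonate (CH2Cl2, 0 °C) should give (5R)-5-[(2R,3E,5E,10R)-13-(furan-3-yl)-2,6,10-trimethyltrideca-3,5-dien-1-yl]-2,2-dimethyl-1,3-dioxolan-4-one F6. The lithium enolate of methyl propanoate (LiN(iPr)2, THF, −78 °C → rt) then acylates at the dioxolanone carbonyl, the hemiketal alkoxide loses acetone, and the freed C5 alkoxide lactonises onto the ester (known acylation of ester enolates by 1,3-dioxolan-4-ones with lactonisation to tetronic acids). After acidification this comes back to the route at target 39.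

**Further compounds**

F1 | step 18 | (2R,4R,5E)-1-[(tert-butyldiphenylsilyl)oxy]-6-iodo-4-methylhex-5-en-2-yl propanoate | CC(C)(C)[Si](c1ccccc1)(c1ccccc1)OC[C@@H](C[C@@H](C)/C=C/I)OC(=O)CC
F2 | step 17 | 3-[(4R,8E)-10-bromo-4,8-dimethyldec-8-en-1-yl]furan | BrC/C=C(\C)CCC[C@@H](C)CCCc1ccoc1
F3 | step 17 | 3-[(4R,8E)-10-(benzenesulfonyl)-4,8-dimethyldec-8-en-1-yl]furan | O=S(=O)(C/C=C(\C)CCC[C@@H](C)CCCc1ccoc1)c1ccccc1
F4 | step 17 | (2R,4R,7E,12R)-5-acetoxy-6-(benzenesulfonyl)-1-[(tert-butyldiphenylsilyl)oxy]-15-(furan-3-yl)-4,8,12-trimethylpentadec-7-en-2-yl propanoate (mixture at C5 and C6) | CC(C)(C)[Si](c1ccccc1)(c1ccccc1)OC[C@@H](C[C@@H](C)C(OC(C)=O)C(/C=C(\C)CCC[C@@H](C)CCCc1ccoc1)S(=O)(=O)c1ccccc1)OC(=O)CC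
F5 | step 22 | (2R,4R,5E,7E,12R)-15-(furan-3-yl)-2-hydroxy-4,8,12-trimethylpentadeca-5,7-dienoic acid | OC(=O)[C@@H](C[C@@H](C)/C=C/C=C(\C)CCC[C@@H](C)CCCc1ccoc1)O
F6 | step 22 | (5R)-5-[(2R,3E,5E,10R)-13-(furan-3-yl)-2,6,10-trimethyltrideca-3,5-dien-1-yl]-2,2-dimethyl-1,3-dioxolan-4-one | CC1(C)OC(=O)[C@@H](C[C@@H](C)/C=C/C=C(\C)CCC[C@@H](C)CCCc2ccoc2)O1
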